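**Strategy.** Everything rests on closing the indane cyclopentane last. Its benzylic CH(4-hydroxyphenyl) carbon is the δ-carbon of the enone (O=C–CH=C–CH–CHAr) in the bicyclo[3.2.1]octenedione, and the fused resorcinol ring is bound to the neighbouring ring-fusion carbon. The precursor is therefore a 2,4-dienone with an exocyclic 4-methoxybenzylidene group and a free 3,5-dimethoxyphenyl ring beside it. A Lewis acid makes the vinylogous oxocarbenium ion, the aryl ring adds to its benzylic end (1,6-Friedel–Crafts) and the dienol re-ketonises: one operation forms the ring, two stereocentres and the enone. The dienone comes from an oxidative [5+2] union of a quadrangularin-type bromoresorcinol with resveratrol trimethyl ether.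

Key step: step 9

Assumption: 1, 3, 7, 10 (THF solution) and 13 are taken as commercial, and the ligand antipode in step 3 is the one that gives (R)-5, to be fixed by a test reaction.

Numbering: indane locants are used for 5–12. Compound 15 keeps the same locants as a 3a,5-ethanoindene: C4 is the bridging carbonyl, C6 the enone carbonyl, C7 carries Br, and C8/C9 are the two-carbon bridge on C5/C3a.

Step 1
Reactants: 1 1-[3,5-bis(benzyloxy)phenyl]ethan-1-one
Product: 2 1-[3,5-bis(benzyloxy)-2-bromophenyl]ethan-1-one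
Conditions: NBS (1.05 equiv), MeCN, 0 °C to rt
Reagents that add atoms: N-bromosuccinimide, O=C1CCC(=O)N1Br
Why: Electrophilic aromatic bromination of a 3,5-dialkoxyaryl ketone should go to C2, which is para to one benzyloxy group and ortho to the other, and not to the more hindered C4 between the two ether groups; no stereocentre is formed.

Step 2
Reactants: 2 1-[3,5-bis(benzyloxy)-2-bromophenyl]ethan-1-one; 3 4-methoxybenzaldehyde
Product: 4 (E)-1-[3,5-bis(benzyloxy)-2-bromophenyl]-3-(4-methoxyphenyl)prop-2-en-1-one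
Conditions: KOH, EtOH–THF, rt
Reagents that add atoms: none
Why: Claisen–Schmidt condensation of the methyl ketone with a non-enolisable aldehyde, followed by E1cB loss of water, should give the conjugated (E)-enone as the stable isomer.

Step 3
Reactants: 4 (E)-1-[3,5-bis(benzyloxy)-2-bromophenyl]-3-(4-methoxyphenyl)prop-2-en-1-one
Product: 5 (3R)-4,6-bis(benzyloxy)-3-(4-methoxyphenyl)-2,3-dihydro-1H-inden-1-one
Conditions: Pd(OAc)2 (5 mol %), (S)-3,5-Xyl-MeO-BIPHEP (6 mol %), HCO2Na, DMF, 90 °C
Reagents that add atoms: none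
Why: Asymmetric intramolecular reductive Heck reaction (conjugate arylation) of a 2'-bromochalcone to a 3-arylindan-1-one: the arylpalladium bromide adds to the enone β-carbon, formate reduces off the palladium enolate, and the chiral bisphosphine sets C3 in the enantio-determining carbopalladation.

Step 4
Reactants: 5 (3R)-4,6-bis(benzyloxy)-3-(4-methoxyphenyl)-2,3-dihydro-1H-inden-1-one
Product: 6 (3R)-4,6-bis(benzyloxy)-7-bromo-3-(4-methoxyphenyl)-2,3-dihydro-1H-inden-1-one
Conditions: NBS (1.05 equiv), MeCN, 0 °C to rt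
Reagents that add atoms: N-bromosuccinimide, O=C1CCC(=O)N1Br
Why: Electrophilic aromatic bromination should take C7, para to the C4 ether and ortho to the C6 ether (C5 lies between two benzyloxy groups and the singly activated anisyl ring is much slower); this bromine later blocks C7 in step 8.

Step 5
Reactants: 6 (3R)-4,6-bis(benzyloxy)-7-bromo-3-(4-methoxyphenyl)-2,3-dihydro-1H-inden-1-one; 7 1-iodo-3,5-dimethoxybenzene
Product: 8 (2R,3R)-4,6-bis(benzyloxy)-7-bromo-2-(3,5-dimethoxyphenyl)-3-(4-methoxyphenyl)-2,3-dihydro-1H-inden-1-one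
Conditions: Pd2(dba)3 (2 mol %), Xantphos (5 mol %), NaOtBu (1.3 equiv), THF, 45 °C
Reagents that add atoms: none
Why: Palladium-catalysed α-arylation of the ketone enolate: oxidative addition should take the unhindered aryl iodide in preference to the di-ortho-substituted, electron-rich C7 bromide, and C2, epimerisable under NaOtBu, should settle trans to the C3 aryl group under thermodynamic control (2R,3R).

Step 6
Reactants: 8 (2R,3R)-4,6-bis(benzyloxy)-7-bromo-2-(3,5-dimethoxyphenyl)-3-(4-methoxyphenyl)-2,3-dihydro-1H-inden-1-one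
Product: 9 (2R,3R)-7-bromo-2-(3,5-dimethoxyphenyl)-4,6-dihydroxy-3-(4-methoxyphenyl)-2,3-dihydro-1H-inden-1-one
Conditions: BCl3 (4 equiv), pentamethylbenzene (6 equiv), CH2Cl2, −78 °C; MeOH quench
Reagents that add atoms: none
Why: Lewis acid O-debenzylation with a cation scavenger: at −78 °C BCl3 should cleave only the benzyl ethers (the benzyl cation is taken up by pentamethylbenzene in a Friedel–Crafts reaction), leaving the aryl methyl ethers, the aryl bromide, the ketone and both stereocentres.

Step 7
Reactants: 9 (2R,3R)-7-bromo-2-(3,5-dimethoxyphenyl)-4,6-dihydroxy-3-(4-methoxyphenyl)-2,3-dihydro-1H-inden-1-one; 10 (4-methoxybenzyl)magnesium chloride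
Product: 12 (1E,2R,3R)-7-bromo-2-(3,5-dimethoxyphenyl)-1-(4-methoxybenzylidene)-3-(4-methoxyphenyl)indane-4,6-diol, via tertiary alcohol 11 (not isolated)
Conditions: 10 (4.5 equiv), THF, 0 °C to rt; aq NH4Cl; crude product, TsOH·H2O (10 mol %), CH2Cl2, rt
Reagents that add atoms: none
Why: Grignard 1,2-addition to the ketone (after deprotonation of both phenols, anti to the C2 aryl group) and acid-catalysed E1 dehydration of the tertiary benzylic alcohol 11 should give the conjugated exocyclic alkene, E because the Z isomer would press the aryl group against C7–Br; the trans C2/C3 arrangement is kept and is also the thermodynamic one.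

Step 8
Reactants: 12 (1E,2R,3R)-7-bromo-2-(3,5-dimethoxyphenyl)-1-(4-methoxybenzylidene)-3-(4-methoxyphenyl)indane-4,6-diol; 13 (E)-3,5,4'-trimethoxystilbene
Product: 15 7-bromo-2,8-bis(3,5-dimethoxyphenyl)-1-[(E)-4-methoxybenzylidene]-3,9-bis(4-methoxyphenyl)-2,3-dihydro-1H-3a,5-ethanoindene-4,6(5H)-dione (bromodienone), via aryloxyiodane 14 (not isolated)
Conditions: PhI(OAc)2 (1.1 equiv), 13 (3 equiv), (CF3)2CHOH–CH2Cl2 (1:4), −40 °C; cold aq NaHCO3
Reagents that add atoms: none
Why: Cationic [5+2] cycloaddition of an oxidatively generated phenoxonium (oxidopentadienyl) cation with an aryl alkene, the phenol–alkene cycloaddition known for alkoxyphenols and propenylbenzenes: of the three cationic ring carbons (C3a, C5, C7) C7 is blocked by bromine and C3a is fully substituted, so the nucleophilic alkene carbon of 13 (the one that leaves a 4-methoxybenzyl cation) should bond to C5 and the cation then close on C3a, the β-carbon of the C4 enol, on the face anti to the C3 aryl group, the E alkene giving the trans C8/C9 diaryl unit with the 3,5-dimethoxyphenyl group endo (stacked over the cationic ring) and the anisyl group exo, away from C7–Br and C7a.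

Step 9
Reactants: 15 7-bromo-2,8-bis(3,5-dimethoxyphenyl)-1-[(E)-4-methoxybenzylidene]-3,9-bis(4-methoxyphenyl)-2,3-dihydro-1H-3a,5-ethanoindene-4,6(5H)-dione (bromodienone)
Product: 17 7-bromo hepta-O-methyl ether of 19 (bromoenone), via dienol 16 (not isolated)
Conditions: BF3·OEt2 (20 mol %), CH2Cl2, −78 to −30 °C; aq NaHCO3
Reagents that add atoms: none
Why: BF3 binds the C6 carbonyl of the 2,4-dienone (O=C6–C7(Br)=C7a–C1=CH–Ar) and makes a boron-bound hydroxypentadienyl (vinylogous oxocarbenium) cation whose positive charge rests on the exocyclic benzylic carbon, where the 4-methoxyphenyl group stabilises it. The 3,5-dimethoxyphenyl ring on the neighbouring C2 attacks this carbon through one of its two equivalent ortho positions (each ortho to one methoxy and para to the other), and loss of the arene proton gives dienol 16, which is protonated at the γ-carbon C1 to restore the conjugated enone. The closest known reactions are the Lewis acid Friedel–Crafts 1,6-additions of 3,5-dialkoxyphenyl rings to p-quinone methides and the acid-induced cyclisation of 1-benzylidene-2-arylindanes to aryl-fused bicyclo[3.3.0]octanes, carried over here to a dienone as a vinylogous Friedel–Crafts alkylation. The five-membered ring closes in a cationic 5-endo mode onto a planar delocalised cation (as a 1,3-diarylpropyl cation closes to a 1-arylindane), so the geometric restriction on 5-endo-trig attack at a neutral alkene does not apply. The benzylic centre is set by the E geometry of the alkene and by attack from the face on which the C2 aryl group stands, which puts the aryl group exo (cis to the two ring-fusion hydrogens, also the thermodynamic position), and C1 is set by the cis fusion that a bicyclo[3.3.0]octane demands, the proton arriving on the convex face. The step needs ring closure to outrun heterolysis of the strained C3a–C9 bond and attack by the other electron-rich rings: only the C2 aryl ring can reach the cationic terminus, and a catalytic Lewis acid at low temperature should keep the bicyclo[3.2.1]octenedione intact.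

Step 10
Reactants: 17 7-bromo hepta-O-methyl ether of 19 (bromoenone)
Product: 18 hepta-O-methyl ether of 19
Conditions: Pd(OAc)2 (5 mol %), PPh3 (10 mol %), HCO2Na (3 equiv), DMF, 60 °C
Reagents that add atoms: none
Why: Palladium-catalysed formate hydrogenolysis of the vinylic C–Br bond of an α-bromoenone (oxidative addition, exchange with formate, loss of CO2 to the palladium hydride, reductive elimination) should leave the enone, the non-enolisable 1,3-diketone and every stereocentre untouched.

Step 11
Reactants: 18 hepta-O-methyl ether of 19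
Product: 19 CNP0407321.1 (target)
Conditions: BBr3 (20 equiv), CH2Cl2, −78 to 0 °C; then MeOH, H2O
Reagents that add atoms: none
Why: Global O-demethylation by BBr3 (Lewis acid complexation of each ether oxygen, SN2 attack of bromide on methyl, hydrolysis of the aryl borates) should free the seven phenols; no stereocentre is epimerisable (the diketone bridgeheads cannot enolise and the cis ring fusion is the stable one), and the temperature is held at or below 0 °C to spare the strained C–C bond next to the exo 4-hydroxyphenyl group.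

**Compound list**

1 | 1-[3,5-bis(benzyloxy)phenyl]ethan-1-one | CC(=O)c1cc(OCc2ccccc2)cc(OCc2ccccc2)c1 | starting material
2 | 1-[3,5-bis(benzyloxy)-2-bromophenyl]ethan-1-one | CC(=O)c1cc(OCc2ccccc2)cc(OCc2ccccc2)c1Br | intermediate
3 | 4-methoxybenzaldehyde | COc1ccc(C=O)cc1 | starting material
4 | (E)-1-[3,5-bis(benzyloxy)-2-bromophenyl]-3-(4-methoxyphenyl)prop-2-en-1-one | COc1ccc(/C=C/C(=O)c2cc(OCc3ccccc3)cc(OCc3ccccc3)c2Br)cc1 | intermediate
5 | (3R)-4,6-bis(benzyloxy)-3-(4-methoxyphenyl)-2,3-dihydro-1H-inden-1-one | c1ccccc1COc1cc(OCc3ccccc3)cc2c1[C@@H](c1ccc(OC)cc1)CC2=O | intermediate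
6 | (3R)-4,6-bis(benzyloxy)-7-bromo-3-(4-methoxyphenyl)-2,3-dihydro-1H-inden-1-one | c1ccccc1COc1cc(OCc3ccccc3)c(Br)c2c1[C@@H](c1ccc(OC)cc1)CC2=O | intermediate
7 | 1-iodo-3,5-dimethoxybenzene | COc1cc(I)cc(OC)c1 | starting material
8 | (2R,3R)-4,6-bis(benzyloxy)-7-bromo-2-(3,5-dimethoxyphenyl)-3-(4-methoxyphenyl)-2,3-dihydro-1H-inden-1-one (2,3-trans) | c1ccccc1COc1cc(OCc3ccccc3)c(Br)c2c1[C@@H](c1ccc(OC)cc1)[C@H](c1cc(OC)cc(OC)c1)C2=O | intermediate
9 | (2R,3R)-7-bromo-2-(3,5-dimethoxyphenyl)-4,6-dihydroxy-3-(4-methoxyphenyl)-2,3-dihydro-1H-inden-1-one | Oc1cc(O)c(Br)c2c1[C@@H](c1ccc(OC)cc1)[C@H](c1cc(OC)cc(OC)c1)C2=O | intermediate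
10 | (4-methoxybenzyl)magnesium chloride | COc1ccc(C[Mg]Cl)cc1 | starting material
11 | (2R,3R)-7-bromo-2-(3,5-dimethoxyphenyl)-1-(4-methoxybenzyl)-3-(4-methoxyphenyl)-2,3-dihydro-1H-indene-1,4,6-triol, benzyl group trans to the C2 aryl group | Oc1cc(O)c(Br)c2c1[C@@H](c1ccc(OC)cc1)[C@H](c1cc(OC)cc(OC)c1)[C@@]2(O)Cc1ccc(OC)cc1 | intermediate
12 | (1E,2R,3R)-7-bromo-2-(3,5-dimethoxyphenyl)-1-(4-methoxybenzylidene)-3-(4-methoxyphenyl)-2,3-dihydro-1H-indene-4,6-diol | Oc1cc(O)c(Br)c2c1[C@@H](c1ccc(OC)cc1)[C@H](c1cc(OC)cc(OC)c1)/C2=C\c1ccc(OC)cc1 | intermediate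
13 | (E)-3,5,4'-trimethoxystilbene (resveratrol trimethyl ether) | COc1ccc(/C=C/c2cc(OC)cc(OC)c2)cc1 | starting material
14 | 4-O-[acetoxy(phenyl)-λ3-iodanyl] derivative of 12 | CC(=O)OI(c1ccccc1)Oc1cc(O)c(Br)c2c1[C@@H](c1ccc(OC)cc1)[C@H](c1cc(OC)cc(OC)c1)/C2=C\c1ccc(OC)cc1 | intermediate
15 | 7-bromo-2,8-bis(3,5-dimethoxyphenyl)-1-[(E)-4-methoxybenzylidene]-3,9-bis(4-methoxyphenyl)-2,3-dihydro-1H-3a,5-ethanoindene-4,6(5H)-dione; 2,3-trans, 8,9-trans, 9-aryl exo (towards C4=O), 8-aryl endo, C9 anti to the C3 aryl group | O=C1C(Br)=C2/C(=C/c3ccc(OC)cc3)[C@@H](c3cc(OC)cc(OC)c3)[C@H](c3ccc(OC)cc3)[C@]24C(=O)[C@H]1[C@H](c1cc(OC)cc(OC)c1)[C@H]4c1ccc(OC)cc1 | intermediate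
16 | cyclised dienol (HO–C6=C7(Br)–C7a=C1 tautomer of 17) | OC1=C(Br)C2=C3[C@H](c4ccc(OC)cc4)c4c(OC)cc(OC)cc4[C@H]3[C@H](c3ccc(OC)cc3)[C@]23C(=O)[C@H]1[C@H](c1cc(OC)cc(OC)c1)[C@H]3c1ccc(OC)cc1 | intermediate
17 | 7-bromo hepta-O-methyl ether of 19 (bromine on the enone α-carbon; cis-fused bicyclo[3.3.0]octane, benzylic aryl group exo) | O=C1C(Br)=C2[C@H]3[C@H](c4ccc(OC)cc4)c4c(OC)cc(OC)cc4[C@H]3[C@H](c3ccc(OC)cc3)[C@]23C(=O)[C@H]1[C@H](c1cc(OC)cc(OC)c1)[C@H]3c1ccc(OC)cc1 | intermediate
18 | hepta-O-methyl ether of 19 | O=C1C=C2[C@H]3[C@H](c4ccc(OC)cc4)c4c(OC)cc(OC)cc4[C@H]3[C@H](c3ccc(OC)cc3)[C@]23C(=O)[C@H]1[C@H](c1cc(OC)cc(OC)c1)[C@H]3c1ccc(OC)cc1 | intermediate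
19 | CNP0407321.1: bicyclo[3.2.1]oct-3-ene-2,8-dione fused to a cis-bicyclo[3.3.0]octane that carries the fused resorcinol ring, three 4-hydroxyphenyl groups and one 3,5-dihydroxyphenyl group | O=C1C=C2[C@H]3[C@H](c4ccc(O)cc4)c4c(O)cc(O)cc4[C@H]3[C@H](c3ccc(O)cc3)[C@]23C(=O)[C@H]1[C@H](c1cc(O)cc(O)c1)[C@H]3c1ccc(O)cc1 | target

**Totals.** Total step count: 11. Longest linear sequence: 11 steps (1 to 19; 3, 7, 10 and 13 are bought).

**Steps most likely to fail**

Step 8. The 4-methoxybenzyl cation may be captured by the enol or carbonyl oxygen with rearomatisation (dihydrobenzofuran pathway) instead of by C3a. Acetate may add ipso at C7–Br, the iodane may oxidise the electron-rich alkenes of 12 and 13, and facial or endo/exo control may be incomplete. The fallback makes the cation without an oxidant in the flask. Setting out from 12, PhI(OAc)2 in MeOH at −20 °C should give the 7a-methoxy para-quinol ether of 12 F1, methanol adding para to the oxidised oxygen at the substituted ring-fusion carbon, anti to the neighbouring aryl group. F1 and 13 with BF3·OEt2 (cat.) in CH2Cl2 at −78 °C should lose methanol to the same cation and close to 15, where the route is rejoined.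

Step 9. The Lewis acid may cleave the strained C3a–C9 bond heterolytically (4-methoxybenzyl cation plus a rearomatised ring) faster than the ring closes, or the cation may rotate and give the endo-aryl epimer. The fallback uses stoichiometric silyl activation under a base buffer, with trapping of the cyclised product. From 15, TMSOTf (1.2 equiv) and 2,6-lutidine in CH2Cl2 at −78 °C should give the trimethylsilyl ether of dienol 16 F2, so that no protic acid is present while the C–C bond forms. Hydrolysis with AcOH in wet THF at 0 °C then passes through 16, protonates C1 and returns 17.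

Step 7. The Grignard reagent may enolise the hindered, peri-brominated ketone instead of adding, the bis(phenoxide) magnesium salt may be insoluble, and the acid may scramble the alkene into the ring. The fallback protects first. From 9, TBSCl and imidazole in DMF should give the bis(TBS) ether of 9 F3; 10 (1.5 equiv, THF, 0 °C) should add to give the bis(TBS) ether of 11 F4, which TsOH·H2O in CH2Cl2 dehydrates to the bis(TBS) ether of 12 F5. Bu4NF buffered with AcOH (THF, 0 °C) then returns 12.

**Further compounds**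

F1 | step 8 | 4-bromo-2-(3,5-dimethoxyphenyl)-7-hydroxy-7a-methoxy-3-[(E)-4-methoxybenzylidene]-1-(4-methoxyphenyl)-1,2,3,7a-tetrahydro-5H-inden-5-one (7a-methoxy trans to the 1-aryl group) | O=C1C=C(O)[C@@]2(OC)[C@@H](c3ccc(OC)cc3)[C@H](c3cc(OC)cc(OC)c3)/C(=C\c3ccc(OC)cc3)C2=C1Br
F2 | step 9 | trimethylsilyl ether of dienol 16 | C[Si](C)(C)OC1=C(Br)C2=C3[C@H](c4ccc(OC)cc4)c4c(OC)cc(OC)cc4[C@H]3[C@H](c3ccc(OC)cc3)[C@]23C(=O)[C@H]1[C@H](c1cc(OC)cc(OC)c1)[C@H]3c1ccc(OC)cc1
F3 | step 7 | (2R,3R)-7-bromo-4,6-bis(tert-butyldimethylsilyloxy)-2-(3,5-dimethoxyphenyl)-3-(4-methoxyphenyl)-2,3-dihydro-1H-inden-1-one | CC(C)(C)[Si](C)(C)Oc1cc(O[Si](C)(C)C(C)(C)C)c(Br)c2c1[C@@H](c1ccc(OC)cc1)[C@H](c1cc(OC)cc(OC)c1)C2=O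
F4 | step 7 | (2R,3R)-7-bromo-4,6-bis(tert-butyldimethylsilyloxy)-2-(3,5-dimethoxyphenyl)-1-(4-methoxybenzyl)-3-(4-methoxyphenyl)-2,3-dihydro-1H-inden-1-ol, benzyl group trans to the C2 aryl group | CC(C)(C)[Si](C)(C)Oc1cc(O[Si](C)(C)C(C)(C)C)c(Br)c2c1[C@@H](c1ccc(OC)cc1)[C@H](c1cc(OC)cc(OC)c1)[C@@]2(O)Cc1ccc(OC)cc1
F5 | step 7 | (1E,2R,3R)-7-bromo-4,6-bis(tert-butyldimethylsilyloxy)-2-(3,5-dimethoxyphenyl)-1-(4-methoxybenzylidene)-3-(4-methoxyphenyl)-2,3-dihydro-1H-indene | CC(C)(C)[Si](C)(C)Oc1cc(O[Si](C)(C)C(C)(C)C)c(Br)c2c1[C@@H](c1ccc(OC)cc1)[C@H](c1cc(OC)cc(OC)c1)/C2=C\c1ccc(OC)cc1
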